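**Retrosynthetic overview**
1. Lasiodiplactone A ⇒ (R)-lasiodiplodin + formaldehyde + (S)-2,4-dimethyl-4,5-dihydrofuran. One three-component step makes the ortho-quinone methide at C-11 and closes ring C by [4+2]. This gives the C/D ketal and two stereocentres.
2. Ring B: (R)-lasiodiplodin ⇒ 2-pyridyl thioester of the seco acid (thioesterase-like macrolactonisation, retention), followed by 12-O-demethylation.
3. Seco acid ⇒ benzylic dianion of 2,4-dimethoxy-6-methylbenzoic acid + (R)-8-iodooctan-2-ol, the latter from (R)-propylene oxide, the pentane-1,5-diyl bis-Grignard reagent and I2.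
4. Ring D: dihydrofuran ⇒ (S)-2-methylpent-4-yn-1-ol (cycloisomerisation) ⇒ Evans propargylation.
5. Ring order: A (bought) → B (macrolactone) → D (made in the fragment) → C (last).

Assumption: the biosynthesis is presumed to run from a polyketide thioester by thioesterase macrolactonisation to (R)-lasiodiplodin. C-11, ortho to the free phenol, is then alkylated by a xyloketal-type C7 hydroxy-enone unit (formally an ortho-quinone methide plus a dihydrofuran), and a bicyclic ketal forms.

Lasiodiplodin numbering: C-1 is the carbonyl, C-3 the carbinol, C-11 the aromatic CH next to the chain, and C-13 the aromatic CH between the two oxygens. C-12 carries OH and C-14 carries OMe.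

**Step 1**
Reactants: 1 (R)-propylene oxide; 2 1,5-dibromopentane
Product: 5 (R)-8-iodooctan-2-ol, via bis-Grignard reagent 3 (not isolated), via alkoxide Grignard 4 (not isolated)
Conditions: 2 (3 equiv), Mg, THF, 25–40 °C, decant; CuI (10 mol %), 1 (1 equiv), −30 → 0 °C; I2 (5.5 equiv), −40 → 0 °C; 1 M HCl, aq Na2S2O3
Reagents that add atoms: iodine, II
Why: Copper-catalysed SN2 opening of the epoxide at its CH2 carbon by one end of the bis-Grignard reagent (threefold excess keeps double addition a minor statistical event) leaves the (R) centre of 1 untouched, and iodinolysis of the surviving C–Mg bond installs the primary iodide in the same flask.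

**Step 2**
Reactants: 5 (R)-8-iodooctan-2-ol; 6 2,4-dimethoxy-6-methylbenzoic acid
Product: 8 2-[(8R)-8-hydroxynonyl]-4,6-dimethoxybenzoic acid, via dilithio dianion 7 (not isolated)
Conditions: 6 (1.2 equiv), LiN(iPr)2 (3.5 equiv), THF, −78 → 0 °C; 5, −78 °C → rt; 1 M HCl
Reagents that add atoms: none
Why: Lateral lithiation of the ortho-toluic acid gives a carboxylate-stabilised benzylic dianion that is C-alkylated by the primary iodide (SN2), the third equivalent of base being consumed by the free hydroxyl group of 5, and the carbinol centre takes no part.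

**Step 3**
Reactants: 8 2-[(8R)-8-hydroxynonyl]-4,6-dimethoxybenzoic acid
Product: 10 (R)-O-methyllasiodiplodin, via 2-pyridyl thioester 9 (not isolated)
Conditions: 2,2'-dipyridyl disulfide (1.5 equiv), PPh3 (1.5 equiv), PhMe, rt, 6 h; then syringe pump (12 h) into PhMe, 110 °C, final 1 mM
Reagents that add atoms: none
Why: Corey–Nicolaou double-activation macrolactonisation, in which the acyl thioester is attacked by the remote hydroxyl group as in thioesterase release, a method that tolerates di-ortho-substituted resorcylic acids, so that the acyl–oxygen bond is formed, the (R) centre is retained, and high dilution favours the 12-membered ring B.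

**Step 4**
Reactants: 10 (R)-O-methyllasiodiplodin
Product: 11 (R)-lasiodiplodin
Conditions: NaSEt (4 equiv), DMF, 110 °C, 3 h; 1 M HCl
Reagents that add atoms: none
Why: SN2 demethylation by the soft thiolate takes the unhindered 12-OMe group para to the carbonyl (the better phenoxide leaving group), while the 14-OMe group wedged next to the lactone carbonyl and the hindered secondary-alkyl lactone survive.

**Step 5**
Reactants: 12 (R)-4-benzyl-3-propionyloxazolidin-2-one; 13 propargyl bromide
Product: 15 (R)-4-benzyl-3-[(2S)-2-methylpent-4-ynoyl]oxazolidin-2-one, via sodium Z-enolate 14 (not isolated)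
Conditions: NaN(SiMe3)2 (1.1 equiv), THF, −78 °C; 13 (3 equiv), −78 → −40 °C
Reagents that add atoms: none
Why: Evans asymmetric alkylation, in which the chelated Z-enolate is alkylated on the face opposite the benzyl group, so the (R) auxiliary sets the (2S) methyl centre (dr at least 95:5, the minor isomer removed by chromatography).

**Step 6**
Reactants: 15 (R)-4-benzyl-3-[(2S)-2-methylpent-4-ynoyl]oxazolidin-2-one
Product: 16 (S)-2-methylpent-4-yn-1-ol
Conditions: LiBH4 (1.5 equiv), H2O (1.5 equiv), Et2O, 0 °C; aq NaOH
Reagents that add atoms: none
Why: Reductive cleavage of the exocyclic imide carbonyl by borohydride releases the primary alcohol and the recoverable auxiliary without epimerisation, and the alkyne is inert.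

**Step 7**
Reactants: 16 (S)-2-methylpent-4-yn-1-ol
Product: 18 (4S)-2,4-dimethyl-4,5-dihydrofuran, via exocyclic enol ether 17 (not isolated)
Conditions: NaNH2 (10 mol %), neat, 120 °C, product distilled out
Reagents that add atoms: none
Why: Base-catalysed 5-exo-dig hydroalkoxylation of the alkyne closes ring D, and allylic deprotonation–reprotonation moves the double bond into the ring to give the more stable trisubstituted enol ether, the redox-neutral equivalent of cyclodehydrating the biosynthetic hydroxy ketone, while the C-4 centre takes no part.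

**Step 8**
Reactants: 11 (R)-lasiodiplodin; 18 (4S)-2,4-dimethyl-4,5-dihydrofuran
Product: 22 lasiodiplactone A, via bromomagnesium phenoxide 19 (not isolated), via hydroxymethyl phenoxide 20 (not isolated), via ortho-quinone methide 21 (not isolated)
Conditions: EtMgBr (1.05 equiv), PhMe (0.05 M), 0 °C → rt; (CH2O)n (1.5 equiv), 18 (4 equiv), sealed tube, 90 °C, 14 h; aq NH4Cl
Reagents that add atoms: formaldehyde (from paraformaldehyde), C=O
Why: Proposed new method: the magnesium phenoxide 19 binds formaldehyde and delivers it through a six-membered chelate to an ortho carbon, expected to be C-11 (para to OMe) because C-13 lies between two oxygens and is screened by the in-plane O-methyl group, as seen when 3-alkoxyphenols and orcinol ethers react para to the alkoxy group; chelate 20 then loses Mg(OH)Br to give ortho-quinone methide 21, which the excess electron-rich enol ether 18 traps in an inverse-electron-demand hetero-Diels–Alder reaction (CH2 to C-3, oxygen to C-2 of the dihydrofuran) that closes ring C, the cis C/D fusion following from suprafacial addition and attack anti to the C-4 methyl group letting the single (S) centre of 18 set the ring-fusion CH (S) and the ketal carbon (S), which is also the thermodynamically preferred ketal; the proton-poor basic medium keeps 18 from reverting to 17, which would give a spiroketal; the closest known reaction types are the trapping by vinyl ethers of ortho-quinone methides made from magnesium phenoxides and aldehydes, and the two-component cycloaddition of preformed ortho-quinone methide precursors with 2,4-dimethyl-4,5-dihydrofuran in the xyloketal and alboatrin series.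

**Compound list**
1 | (R)-propylene oxide, (2R)-2-methyloxirane | C[C@@H]1CO1 | starting material
2 | 1,5-dibromopentane | BrCCCCCBr | starting material
3 | pentane-1,5-diylbis(magnesium bromide) | Br[Mg]CCCCC[Mg]Br | intermediate
4 | bromomagnesium (2R)-8-(bromomagnesio)octan-2-olate | C[C@@H](O[Mg]Br)CCCCCC[Mg]Br | intermediate
5 | (R)-8-iodooctan-2-ol | C[C@@H](O)CCCCCCI | intermediate
6 | 2,4-dimethoxy-6-methylbenzoic acid | COc1cc(C)c(C(=O)O)c(OC)c1 | starting material
7 | lithium 2-(lithiomethyl)-4,6-dimethoxybenzoate (dianion of 6) | [Li+].[Li+].[CH2-]c1cc(OC)cc(OC)c1C(=O)[O-] | intermediate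
8 | 2-[(8R)-8-hydroxynonyl]-4,6-dimethoxybenzoic acid | C[C@@H](O)CCCCCCCc1cc(OC)cc(OC)c1C(=O)O | intermediate
9 | S-pyridin-2-yl 2-[(8R)-8-hydroxynonyl]-4,6-dimethoxybenzenecarbothioate | C[C@@H](O)CCCCCCCc1cc(OC)cc(OC)c1C(=O)Sc1ccccn1 | intermediate
10 | (R)-O-methyllasiodiplodin, (3R)-12,14-dimethoxy-3-methyl-3,4,5,6,7,8,9,10-octahydro-1H-2-benzoxacyclododecin-1-one | COc1cc(OC)cc2c1C(=O)O[C@H](C)CCCCCCC2 | intermediate
11 | (R)-lasiodiplodin, the 12-hydroxy-14-methoxy analogue of 10 | COc1cc(O)cc2c1C(=O)O[C@H](C)CCCCCCC2 | intermediate
12 | (R)-4-benzyl-3-propionyloxazolidin-2-one | CCC(=O)N1[C@H](Cc2ccccc2)COC1=O | starting material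
13 | propargyl bromide | C#CCBr | starting material
14 | sodium (Z)-enolate of 12 | C/C=C(\[O-])N1[C@H](Cc2ccccc2)COC1=O.[Na+] | intermediate
15 | (R)-4-benzyl-3-[(2S)-2-methylpent-4-ynoyl]oxazolidin-2-one | C#CC[C@H](C)C(=O)N1[C@H](Cc2ccccc2)COC1=O | intermediate
16 | (S)-2-methylpent-4-yn-1-ol | C#CC[C@H](C)CO | intermediate
17 | (4S)-4-methyl-2-methylideneoxolane | C=C1C[C@H](C)CO1 | intermediate
18 | (4S)-2,4-dimethyl-4,5-dihydrofuran | CC1=C[C@H](C)CO1 | intermediate
19 | bromomagnesium 12-phenoxide of (R)-lasiodiplodin | COc1cc(O[Mg]Br)cc2c1C(=O)O[C@H](C)CCCCCCC2 | intermediate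
20 | bromomagnesium phenoxide of 11-(hydroxymethyl)-(R)-lasiodiplodin | COc1cc(O[Mg]Br)c(CO)c2c1C(=O)O[C@H](C)CCCCCCC2 | intermediate
21 | 11-methylidene-12-oxo ortho-quinone methide of (R)-lasiodiplodin | COC1=CC(=O)C(=C)C2=C1C(=O)O[C@H](C)CCCCCCC2 | intermediate
22 | lasiodiplactone A (lactone carbinol R; ring-fusion CH S; CH–CH3 S; ketal carbon S) | COc1cc2c(c3c1C(=O)O[C@H](C)CCCCCCC3)C[C@H]1[C@H](C)CO[C@@]1(C)O2 | target

**Step count**
Total steps: 8. Longest linear sequence: 5 (steps 1, 2, 3, 4 and 8).

**Steps most likely to fail**

1) Step 8. The possible failures are attack at C-13, further oxidation of 20 to the salicylaldehyde, diarylmethane formation from 21 and 19, and a modest facial ratio.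

The fallback sets out from 18 (with 11) and comes back at 22. It reverses the polarity of the union, so the arene becomes the nucleophile and the C7 unit the electrophile. Vilsmeier–Haack formylation of 18 at its nucleophilic C-3 (POCl3, DMF, CH2Cl2, 0 °C; aq K2CO3) gives (4S)-2,4-dimethyl-4,5-dihydrofuran-3-carbaldehyde F1. Reduction with iBu2AlH (CH2Cl2, −78 °C) gives [(4S)-2,4-dimethyl-4,5-dihydrofuran-3-yl]methanol F2. BF3·OEt2 with MgSO4 (Et2O, 0 °C) then ionises F2 in the presence of neutral 11. Friedel–Crafts attack para to the methoxy group is followed by acid-equilibrated ketalisation, which delivers 22 as the thermodynamic isomer. Because the CH2 carbon is already fixed at C-3, no spiroketal can form.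

2) Step 3. The acyl group is hindered, and the 12-membered ring competes with the diolide.

The fallback sets out from 3 and comes back at 10. It activates the alcohol instead of the acid, closing the ring with inversion, so the chain is made in the mirror-image series. Opening bought (S)-propylene oxide (C[C@H]1CO1) with 3 under CuI catalysis gives bromomagnesium (2S)-8-(bromomagnesio)octan-2-olate F3. An iodine quench gives (S)-8-iodooctan-2-ol F4. Alkylation of dianion 7 with F4 gives 2-[(8S)-8-hydroxynonyl]-4,6-dimethoxybenzoic acid F5. Mitsunobu macrolactonisation (PPh3, DIAD, PhMe, 2 mM, rt) lets the unhindered carboxylate displace the activated carbinol by SN2, which gives the (R) lactone 10.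

3) Step 1. The difficulties are statistical mono-opening, double addition, and coupling during the iodine quench.

The fallback sets out from 1 and comes back at 5. It replaces the statistical desymmetrisation by a pre-differentiated dihalide. Bought 1-bromo-5-chloropentane (ClCCCCCBr) takes up Mg only at the C–Br bond and gives 5-chloropentylmagnesium bromide F6. CuI-catalysed opening of 1 gives (R)-8-chlorooctan-2-ol F7. Finkelstein exchange (NaI, acetone, reflux) then gives 5, at the cost of one more step.

**Further compounds**
F1 | step 8 | (4S)-2,4-dimethyl-4,5-dihydrofuran-3-carbaldehyde | CC1=C(C=O)[C@H](C)CO1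
F2 | step 8 | [(4S)-2,4-dimethyl-4,5-dihydrofuran-3-yl]methanol | CC1=C(CO)[C@H](C)CO1
F3 | step 3 | bromomagnesium (2S)-8-(bromomagnesio)octan-2-olate | C[C@H](O[Mg]Br)CCCCCC[Mg]Br
F4 | step 3 | (S)-8-iodooctan-2-ol | C[C@H](O)CCCCCCI
F5 | step 3 | 2-[(8S)-8-hydroxynonyl]-4,6-dimethoxybenzoic acid | C[C@H](O)CCCCCCCc1cc(OC)cc(OC)c1C(=O)O
F6 | step 1 | 5-chloropentylmagnesium bromide | ClCCCCC[Mg]Br
F7 | step 1 | (R)-8-chlorooctan-2-ol | C[C@@H](O)CCCCCCCl
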